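**Plan**

1. Skeleton numbering used below: ten-membered ring C1–C10; cyclohexene (ring A) C1, C10–C14 with C15 on C1 and C20 on C11; γ-lactone O–C7, C8, C17 (C18), C19; C16 is the CH2OAc on C5.
2. Cuts, latest first: lactone O–C7 together with C16–OAc (diene 1,4-oxidation); C6=C7 with C5=C16 (ring-closing enyne metathesis); C8–C17 (aldol); C8–C9 (alkoxyallylboration); C11=C12 (RCM); C13–C14; C1–C10 (Ireland–Claisen); C1–C2 (aldol); C3–C4 (allylboration).
3. Forward: the chain C14–C1–C2–C3–C4–C5≡C6 is made first, C9–C10–C11 is added in the Claisen step, ring A is closed by RCM, the C7–C9/C17–C19 arm is built on C10, the ten-membered ring is closed by enyne metathesis, and the γ-lactone is the last ring to close.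
4. Enabling feature: O–C7–C6=C5–C16–OAc is a 1,4-dioxygenated but-2-ene, the imprint of a 1,4-oxidation of the cross-conjugated diene C16=C5–C6=C7, and C19 lies γ,δ to C7 through C17–C8. One event therefore closes the lactone (5-exo), sets C7, fixes the 5Z alkene and brings in the C16 acetate from acetic acid.
5. Stereochemistry: C4 and C9 by reagent control (isopinocampheyl boranes); C2 by a thiazolidinethione auxiliary; C1 and C10 relayed from C2 through a chair Claisen; C14 by C2-directed anti reduction; C8 from C9 (Felkin–Anh) and C17 from the closed aldol transition state; C7 from C8 in the key step.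

Key step: step 22

Assumption: compounds 2, 6, 8 and 22 are purchased; each is otherwise one routine step from bulk chemicals.

**Route**

Step 1
Reactants: 1 3-(trimethylsilyl)prop-2-ynal; 2 (+)-B-allyldiisopinocampheylborane
Product: 3 (R)-1-(trimethylsilyl)hex-5-en-1-yn-3-ol
Conditions: Et2O, −78 °C; then HOCH2CH2NH2, 23 °C
Reagents that add atoms: none
Why: Brown allylboration through a six-membered chair transition state, in which the isopinocampheyl groups of 2 should direct the allyl group to the Re face of the ynal and so set C4 (R).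

Step 2
Reactants: 3 (R)-1-(trimethylsilyl)hex-5-en-1-yn-3-ol
Product: 4 (R)-3-(tert-butyldiphenylsilyloxy)-1-(trimethylsilyl)hex-5-en-1-yne
Conditions: t-BuPh2SiCl, imidazole, DMF, 23 °C
Reagents that add atoms: tert-butyl(chloro)diphenylsilane, CC(C)(C)[Si](Cl)(c1ccccc1)c1ccccc1
Why: Standard silylation of a secondary alcohol; this robust ether should survive every step up to the last one.

Step 3
Reactants: 4 (R)-3-(tert-butyldiphenylsilyloxy)-1-(trimethylsilyl)hex-5-en-1-yne
Product: 5 (R)-3-(tert-butyldiphenylsilyloxy)-5-(trimethylsilyl)pent-4-ynal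
Conditions: OsO4 (2 mol %), NaIO4, 2,6-lutidine, dioxane–H2O, 23 °C
Reagents that add atoms: sodium periodate (oxygen source for the aldehyde by way of OsO4), [Na+].[O-]I(=O)(=O)=O
Why: Lemieux–Johnson cleavage of the terminal alkene to the C2 aldehyde; the silylated alkyne is much less reactive toward OsO4 and should stay intact.

Step 4
Reactants: 5 (R)-3-(tert-butyldiphenylsilyloxy)-5-(trimethylsilyl)pent-4-ynal; 6 (R)-4-benzyl-3-propanoyl-1,3-thiazolidine-2-thione
Product: 7 syn-aldol imide (acyl C14, then C1 (R), C2 (S), C3, C4 (R), C5≡C6)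
Conditions: TiCl4, i-Pr2NEt, N-methyl-2-pyrrolidinone, CH2Cl2, −78 to 0 °C
Reagents that add atoms: none
Why: Titanium enolate aldol addition of an N-acylthiazolidinethione through a chair transition state; the (R)-benzyl auxiliary should give the syn adduct with C2 (S), and the configuration at C1 does not matter because step 7 erases it.

Step 5
Reactants: 8 (E)-4,4-dimethoxy-2-methylbut-2-enal
Product: 9 (E)-4,4-dimethoxy-2-methylbut-2-en-1-ol
Conditions: NaBH4, MeOH, 0 °C
Reagents that add atoms: none
Why: 1,2-Reduction of the enal by borohydride, which leaves the acetal and the (E)-alkene untouched.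

Step 6
Reactants: 7 syn-aldol imide; 9 (E)-4,4-dimethoxy-2-methylbut-2-en-1-ol
Product: 10 (E)-4,4-dimethoxy-2-methylbut-2-enyl (2R,3S,5R)-5-(tert-butyldiphenylsilyloxy)-3-hydroxy-2-methyl-7-(trimethylsilyl)hept-6-ynoate
Conditions: DMAP, CH2Cl2, 23 °C
Reagents that add atoms: none
Why: Acyl transfer from the activated N-acylthiazolidinethione to the primary allylic alcohol, which should release the auxiliary without touching the β-hydroxyl or C2.

Step 7
Reactants: 10 allylic β-hydroxy ester
Product: 13 Claisen acid (C14 acid, quaternary C1, C10 bearing the C9 acetal and an isopropenyl group), via dilithium enolate alkoxide 11 (not isolated), via dilithium carboxylate alkoxide 12 (not isolated)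
Conditions: LiN(i-Pr)2 (3 equiv), THF, −78 °C, then 23 to 50 °C; cold dilute HCl work-up
Reagents that add atoms: none
Why: Dianionic Ireland–Claisen rearrangement, in which the lithium alkoxide–enolate chelate should fix the enolate geometry (O–Li cis to C2), the allyl unit should add to the enolate face anti to the C3 chain, and the chair transition state with the (E)-alkene should turn this into quaternary C1 and C10 with C2 and C9 trans on the future ring A.

Step 8
Reactants: 13 Claisen acid
Product: 14 N-methoxy-N-methylamide of 13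
Conditions: MeNH(OMe)·HCl, EDC·HCl, HOBt, N-methylmorpholine, CH2Cl2, 0 to 23 °C
Reagents that add atoms: N,O-dimethylhydroxylamine hydrochloride, CNOC.Cl
Why: Carbodiimide amide coupling, which should convert the hindered acid into a Weinreb amide without epimerizable positions being at risk (C1 is quaternary).

Step 9
Reactants: 14 Weinreb amide; 15 allylmagnesium bromide
Product: 16 β-hydroxy allyl ketone (C14 ketone carrying C13H2–C12H=CH2)
Conditions: THF, −78 to −20 °C; NH4Cl quench at −78 °C
Reagents that add atoms: none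
Why: Weinreb ketone synthesis, in which the chelated tetrahedral intermediate should prevent over-addition and the cold quench should keep the β,γ-unsaturated ketone out of conjugation.

Step 10
Reactants: 16 β-hydroxy allyl ketone
Product: 17 1,3-anti diol (C14 (S) carbinol)
Conditions: Me4NBH(OAc)3, AcOH–MeCN, −30 °C
Reagents that add atoms: none
Why: Evans–Saksena reduction, in which hydride is delivered inside a chair from the alkoxyborohydride formed at the C2 hydroxyl, so that the 1,3-anti diol and thus C14 (S) should result.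

Step 11
Reactants: 17 1,3-anti diol
Product: 18 ring A diol (cyclohexene C1, C10–C14 closed, C11=C12 trisubstituted)
Conditions: second-generation Grubbs catalyst (5 mol %), CH2Cl2, 40 °C
Reagents that add atoms: none
Why: Ring-closing metathesis of the allyl and isopropenyl groups to a six-membered trisubstituted alkene, a closure that should outrun any reaction of the silyl-capped alkyne.

Step 12
Reactants: 18 ring A diol
Product: 19 terminal alkyne
Conditions: K2CO3, MeOH, 23 °C
Reagents that add atoms: none
Why: Base-catalysed methanolysis of the alkynyl–silicon bond, done here because no ester is yet present and the ring A metathesis is over.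

Step 13
Reactants: 19 terminal alkyne diol
Product: 20 2,14-diacetate
Conditions: Ac2O, DMAP, pyridine, 23 °C
Reagents that add atoms: acetic anhydride, CC(=O)OC(C)=O
Why: DMAP-catalysed acetylation of the two secondary hydroxyls, which puts the C2 and C14 acetates of the target in place.

Step 14
Reactants: 20 diacetate acetal
Product: 21 C9 aldehyde
Conditions: PPTS, acetone–H2O, 40 °C
Reagents that add atoms: water, O
Why: Mild acid hydrolysis of the dimethyl acetal, chosen to spare the silyl ether and to avoid epimerization or conjugation at the allylic C10.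

Step 15
Reactants: 21 C9 aldehyde; 22 allyl 4-methoxybenzyl ether
Product: 24 C9 (S) alcohol with syn C8 (S) 4-methoxybenzyl ether and a vinyl group on C8, via (Z)-alkoxyallylborane 23 (not isolated)
Conditions: 22, s-BuLi, THF, −78 °C; (+)-Ipc2BOMe; BF3·OEt2; then 21, −78 °C; HOCH2CH2NH2, 23 °C
Reagents that add atoms: none
Why: Brown γ-alkoxyallylboration through a chair transition state, in which reagent control (Re-face attack) should override the Felkin preference of the α-branched aldehyde and set C9 (S), while the (Z)-reagent gives the syn C8 ether, a centre that step 18 erases.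

Step 16
Reactants: 24 C9 alcohol
Product: 25 9-O-triethylsilyl ether
Conditions: Et3SiOTf, 2,6-lutidine, CH2Cl2, −78 °C
Reagents that add atoms: triethylsilyl trifluoromethanesulfonate, CC[Si](CC)(CC)OS(=O)(=O)C(F)(F)F
Why: Silylation of the hindered C9 hydroxyl with a non-chelating group that is needed for Felkin–Anh control in step 19 and can later be removed beside the tert-butyldiphenylsilyl ether.

Step 17
Reactants: 25 silyl ether
Product: 26 C8 allylic alcohol
Conditions: DDQ, CH2Cl2–pH 7 buffer, 0 °C
Reagents that add atoms: none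
Why: Oxidative cleavage of the 4-methoxybenzyl ether by hydride abstraction, which should not affect the isolated alkenes, the alkyne, the acetates or the silyl ethers.

Step 18
Reactants: 26 C8 allylic alcohol
Product: 27 α′-silyloxy enone (C8 ketone with vinyl C7=CH2)
Conditions: Dess–Martin periodinane, NaHCO3, CH2Cl2, 0 °C
Reagents that add atoms: none
Why: Dess–Martin oxidation of the allylic alcohol under buffered, non-epimerizing conditions, which gives the vinyl ketone for the next step.

Step 19
Reactants: 27 α′-silyloxy enone; 28 allyl propanoate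
Product: 29 aldol adduct (C8 tertiary alcohol with vinyl, C17 with CH3, allyl ester at C19)
Conditions: 28, LiN(i-Pr)2, THF–DMPU, −78 °C; then 27, −78 °C; AcOH quench at −78 °C
Reagents that add atoms: none
Why: Aldol addition of the lithium (Z)-ester enolate to the ketone through a Zimmerman–Traxler chair, where kinetic 1,2-addition, attack anti to the C9–O bond (polar Felkin–Anh, non-chelating silyl ether) and the bulky C9 branch equatorial should set C8 and place the C18 methyl syn to the new hydroxyl, giving C17 (R).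

Step 20
Reactants: 29 allyl ester
Product: 30 carboxylic acid
Conditions: Pd(PPh3)4 (5 mol %), morpholine, THF, 23 °C
Reagents that add atoms: none
Why: Tsuji–Trost deallylation by zerovalent palladium with morpholine as allyl acceptor, which should free the acid under neutral conditions while C9 stays silylated so that no lactone can form toward O9.

Step 21
Reactants: 30 enyne acid
Product: 32 macrocyclic diene acid (ten-membered ring closed through (6Z)-C6=C7, exocyclic C5=C16), via acyclic 1,3-diene 31 (not isolated)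
Conditions: second-generation Grubbs catalyst (15 mol %), ethylene (1 atm), toluene, 23 °C; then argon, 1 mM, 80 °C
Reagents that add atoms: ethylene, C=C
Why: Ring-closing enyne metathesis in the endo sense, run as ethylene cross enyne metathesis to the 2-substituted butadiene 31 followed by diene–ene ring closure onto the C8 vinyl group; the ten-membered ring should favour the (6Z)-alkene, and the C5=C16 and C11=C12 alkenes should stay out of the reaction.

Step 22
Reactants: 32 macrocyclic diene acid
Product: 33 γ-lactone with C16 acetate and (5Z)-alkene (9-O-SiEt3, 4-O-SiPh2t-Bu)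
Conditions: Pd(OAc)2 (10 mol %), 1,4-benzoquinone, LiOAc, AcOH–acetone (1:4), 23 °C
Reagents that add atoms: acetic acid, CC(=O)O
Why: Palladium diacetate binds the C6=C7 bond of the cross-conjugated diene on the face away from the tethered carboxyl, whose oxygen attacks C7 by trans-oxypalladation to give an η3-allylpalladium over C6–C5–C16; acetate then attacks the primary terminus C16 and benzoquinone returns zerovalent palladium to the divalent state. The closest known reaction type is the palladium-catalysed 1,4-acyloxylation of conjugated dienes with an internal carboxylic acid as first nucleophile (1,4-oxylactonization). The γ-lactone closes in the 5-exo-trig mode on the γ,δ-unsaturated acid. C7 (S) is controlled by C8: A(1,3) strain between C5 and the C8 substituents of the (6Z)-alkene holds C9 out of the alkene plane and C17 perpendicular to it, so the carboxylate reaches one face only. The step needs 1,4- over 1,2-addition, which attack at the unhindered primary C16 to form the trisubstituted alkene should secure, and the 5Z geometry, which the ring should secure because only the allyl isomer with C4 and C7 cis fits the ten-membered ring. It also needs the carboxyl to win over the tertiary 8-OH, which could only close a three-membered ring at C7.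

Step 23
Reactants: 33 silylated lactone
Product: 34 9-hydroxy lactone
Conditions: HF·pyridine, pyridine, THF, 0 °C
Reagents that add atoms: none
Why: Selective fluoride cleavage of the triethylsilyl ether beside the far more stable tert-butyldiphenylsilyl ether; the C19 carbonyl is now held in the C7 lactone, and the product is acetylated at once to forestall acyl migration to O9.

Step 24
Reactants: 34 9-hydroxy lactone
Product: 35 4-O-tert-butyldiphenylsilyl ether of the target
Conditions: Ac2O, DMAP, pyridine, CH2Cl2, 0 to 23 °C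
Reagents that add atoms: acetic anhydride, CC(=O)OC(C)=O
Why: Acetylation of the secondary C9 hydroxyl, which should leave the tertiary C8 hydroxyl free and cannot reach the silylated C4 oxygen.

Step 25
Reactants: 35 silyl ether
Product: 36 target CNP0226727.2
Conditions: Bu4NF, AcOH (1:1), THF, 23 °C
Reagents that add atoms: none
Why: Buffered fluoride desilylation of the allylic C4 ether, with acetic acid present to suppress acetyl migration and lactone opening.

**Compound list**

1 | 3-(trimethylsilyl)prop-2-ynal | C[Si](C)(C)C#CC=O | starting material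
2 | (+)-B-allyldiisopinocampheylborane (reagent derived from (−)-α-pinene) | C=CCB([C@H]1C[C@H]2C[C@@H]([C@@H]1C)C2(C)C)[C@H]1C[C@H]2C[C@@H]([C@@H]1C)C2(C)C | starting material
3 | (R)-1-(trimethylsilyl)hex-5-en-1-yn-3-ol | C[Si](C)(C)C#C[C@H](O)CC=C | intermediate
4 | (R)-3-(tert-butyldiphenylsilyloxy)-1-(trimethylsilyl)hex-5-en-1-yne | C[Si](C)(C)C#C[C@H](O[Si](c1ccccc1)(c1ccccc1)C(C)(C)C)CC=C | intermediate
5 | (R)-3-(tert-butyldiphenylsilyloxy)-5-(trimethylsilyl)pent-4-ynal (CHO = C2, silyloxy carbon = C4) | C[Si](C)(C)C#C[C@H](O[Si](c1ccccc1)(c1ccccc1)C(C)(C)C)CC=O | intermediate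
6 | (R)-4-benzyl-3-propanoyl-1,3-thiazolidine-2-thione | CCC(=O)N1C(=S)SC[C@H]1Cc1ccccc1 | starting material
7 | syn-aldol imide: (2R,3S,5R)-5-(tert-butyldiphenylsilyloxy)-3-hydroxy-2-methyl-7-(trimethylsilyl)hept-6-ynoyl derivative of (R)-4-benzyl-1,3-thiazolidine-2-thione | O=C(N1C(=S)SC[C@H]1Cc1ccccc1)[C@H](C)[C@@H](O)C[C@@H](O[Si](c1ccccc1)(c1ccccc1)C(C)(C)C)C#C[Si](C)(C)C | intermediate
8 | (E)-4,4-dimethoxy-2-methylbut-2-enal | O=C/C(C)=C/C(OC)OC | starting material
9 | (E)-4,4-dimethoxy-2-methylbut-2-en-1-ol | OC/C(C)=C/C(OC)OC | intermediate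
10 | (E)-4,4-dimethoxy-2-methylbut-2-enyl (2R,3S,5R)-5-(tert-butyldiphenylsilyloxy)-3-hydroxy-2-methyl-7-(trimethylsilyl)hept-6-ynoate | COC(OC)/C=C(\C)COC(=O)[C@H](C)[C@@H](O)C[C@@H](O[Si](c1ccccc1)(c1ccccc1)C(C)(C)C)C#C[Si](C)(C)C | intermediate
11 | dilithium enolate alkoxide of 10 (enolate O–Li cis to C2; not isolated) | [Li]O/C(OC/C(C)=C/C(OC)OC)=C(/C)[C@@H](O[Li])C[C@@H](O[Si](c1ccccc1)(c1ccccc1)C(C)(C)C)C#C[Si](C)(C)C | intermediate
12 | dilithium carboxylate alkoxide of 13 (not isolated) | [Li]OC(=O)[C@](C)([C@@H](O[Li])C[C@@H](O[Si](c1ccccc1)(c1ccccc1)C(C)(C)C)C#C[Si](C)(C)C)[C@@H](C(OC)OC)C(C)=C | intermediate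
13 | Claisen acid: (2S,3S,5R)-5-(tert-butyldiphenylsilyloxy)-2-[(2S)-1,1-dimethoxy-3-methylbut-3-en-2-yl]-3-hydroxy-2-methyl-7-(trimethylsilyl)hept-6-ynoic acid | OC(=O)[C@](C)([C@@H](O)C[C@@H](O[Si](c1ccccc1)(c1ccccc1)C(C)(C)C)C#C[Si](C)(C)C)[C@@H](C(OC)OC)C(C)=C | intermediate
14 | N-methoxy-N-methylamide of 13 | CON(C)C(=O)[C@](C)([C@@H](O)C[C@@H](O[Si](c1ccccc1)(c1ccccc1)C(C)(C)C)C#C[Si](C)(C)C)[C@@H](C(OC)OC)C(C)=C | intermediate
15 | allylmagnesium bromide | C=CC[Mg]Br | starting material
16 | β-hydroxy allyl ketone (C14 ketone bearing CH2CH=CH2; C1, C2, C4, C10 as in 13) | C=CCC(=O)[C@](C)([C@@H](O)C[C@@H](O[Si](c1ccccc1)(c1ccccc1)C(C)(C)C)C#C[Si](C)(C)C)[C@@H](C(OC)OC)C(C)=C | intermediate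
17 | 1,3-anti diol (C14 (S) carbinol; C1, C2, C4, C10 as in 36) | C=CC[C@H](O)[C@](C)([C@@H](O)C[C@@H](O[Si](c1ccccc1)(c1ccccc1)C(C)(C)C)C#C[Si](C)(C)C)[C@@H](C(OC)OC)C(C)=C | intermediate
18 | ring A diol (cyclohexene closed; 2-OH, 14-OH, C10–CH(OMe)2, 4-OSiPh2t-Bu, C5≡C6–SiMe3) | O[C@H]1CC=C(C)[C@H](C(OC)OC)[C@@]1(C)[C@@H](O)C[C@@H](O[Si](c2ccccc2)(c2ccccc2)C(C)(C)C)C#C[Si](C)(C)C | intermediate
19 | terminal alkyne diol | O[C@H]1CC=C(C)[C@H](C(OC)OC)[C@@]1(C)[C@@H](O)C[C@@H](O[Si](c2ccccc2)(c2ccccc2)C(C)(C)C)C#C | intermediate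
20 | 2,14-diacetate of 19 | CC(=O)O[C@H]1CC=C(C)[C@H](C(OC)OC)[C@@]1(C)[C@@H](OC(C)=O)C[C@@H](O[Si](c2ccccc2)(c2ccccc2)C(C)(C)C)C#C | intermediate
21 | C9 aldehyde | CC(=O)O[C@H]1CC=C(C)[C@H](C=O)[C@@]1(C)[C@@H](OC(C)=O)C[C@@H](O[Si](c2ccccc2)(c2ccccc2)C(C)(C)C)C#C | intermediate
22 | allyl 4-methoxybenzyl ether | C=CCOCc1ccc(OC)cc1 | starting material
23 | (Z)-[3-(4-methoxybenzyloxy)prop-2-enyl]diisopinocampheylborane (not isolated) | COc1ccc(CO/C=C\CB([C@H]2C[C@H]3C[C@@H]([C@@H]2C)C3(C)C)[C@H]2C[C@H]3C[C@@H]([C@@H]2C)C3(C)C)cc1 | intermediate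
24 | C9 (S) alcohol with syn C8 (S) 4-methoxybenzyl ether and vinyl group on C8 | CC(=O)O[C@H]1CC=C(C)[C@H]([C@H](O)[C@@H](OCc2ccc(OC)cc2)C=C)[C@@]1(C)[C@@H](OC(C)=O)C[C@@H](O[Si](c3ccccc3)(c3ccccc3)C(C)(C)C)C#C | intermediate
25 | 9-O-triethylsilyl ether of 24 | CC(=O)O[C@H]1CC=C(C)[C@H]([C@H](O[Si](CC)(CC)CC)[C@@H](OCc2ccc(OC)cc2)C=C)[C@@]1(C)[C@@H](OC(C)=O)C[C@@H](O[Si](c3ccccc3)(c3ccccc3)C(C)(C)C)C#C | intermediate
26 | C8 allylic alcohol | CC(=O)O[C@H]1CC=C(C)[C@H]([C@H](O[Si](CC)(CC)CC)[C@@H](O)C=C)[C@@]1(C)[C@@H](OC(C)=O)C[C@@H](O[Si](c2ccccc2)(c2ccccc2)C(C)(C)C)C#C | intermediate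
27 | α′-silyloxy enone (C8 ketone, vinyl on C8, 9-OSiEt3) | CC(=O)O[C@H]1CC=C(C)[C@H]([C@H](O[Si](CC)(CC)CC)C(=O)C=C)[C@@]1(C)[C@@H](OC(C)=O)C[C@@H](O[Si](c2ccccc2)(c2ccccc2)C(C)(C)C)C#C | intermediate
28 | allyl propanoate | CCC(=O)OCC=C | starting material
29 | aldol adduct (C8 tertiary alcohol with vinyl, C17 (R) methyl, allyl ester at C19) | CC(=O)O[C@H]1CC=C(C)[C@H]([C@H](O[Si](CC)(CC)CC)[C@@](O)(C=C)[C@@H](C)C(=O)OCC=C)[C@@]1(C)[C@@H](OC(C)=O)C[C@@H](O[Si](c2ccccc2)(c2ccccc2)C(C)(C)C)C#C | intermediate
30 | enyne carboxylic acid | CC(=O)O[C@H]1CC=C(C)[C@H]([C@H](O[Si](CC)(CC)CC)[C@@](O)(C=C)[C@@H](C)C(O)=O)[C@@]1(C)[C@@H](OC(C)=O)C[C@@H](O[Si](c2ccccc2)(c2ccccc2)C(C)(C)C)C#C | intermediate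
31 | acyclic 2-substituted buta-1,3-diene acid (C4–C5(=CH2)–CH=CH2; not isolated) | CC(=O)O[C@H]1CC=C(C)[C@H]([C@H](O[Si](CC)(CC)CC)[C@@](O)(C=C)[C@@H](C)C(O)=O)[C@@]1(C)[C@@H](OC(C)=O)C[C@@H](O[Si](c2ccccc2)(c2ccccc2)C(C)(C)C)C(=C)C=C | intermediate
32 | macrocyclic diene acid (ten-membered ring, exocyclic C5=C16, (6Z)-C6=C7, 8-OH, C17H(CH3)CO2H on C8) | C=C1/C=C\[C@@](O)([C@@H](C)C(O)=O)[C@@H](O[Si](CC)(CC)CC)[C@H]2C(C)=CC[C@H](OC(C)=O)[C@]2(C)[C@@H](OC(C)=O)C[C@H]1O[Si](c3ccccc3)(c3ccccc3)C(C)(C)C | intermediate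
33 | γ-lactone with C16 acetate and (5Z)-alkene, 9-O-SiEt3, 4-O-SiPh2t-Bu | CC(=O)OC/C1=C/[C@@H]2OC(=O)[C@H](C)[C@@]2(O)[C@@H](O[Si](CC)(CC)CC)[C@H]2C(C)=CC[C@H](OC(C)=O)[C@]2(C)[C@@H](OC(C)=O)C[C@H]1O[Si](c3ccccc3)(c3ccccc3)C(C)(C)C | intermediate
34 | 9-hydroxy lactone | CC(=O)OC/C1=C/[C@@H]2OC(=O)[C@H](C)[C@@]2(O)[C@@H](O)[C@H]2C(C)=CC[C@H](OC(C)=O)[C@]2(C)[C@@H](OC(C)=O)C[C@H]1O[Si](c3ccccc3)(c3ccccc3)C(C)(C)C | intermediate
35 | 4-O-tert-butyldiphenylsilyl ether of the target | CC(=O)OC/C1=C/[C@@H]2OC(=O)[C@H](C)[C@@]2(O)[C@@H](OC(C)=O)[C@H]2C(C)=CC[C@H](OC(C)=O)[C@]2(C)[C@@H](OC(C)=O)C[C@H]1O[Si](c3ccccc3)(c3ccccc3)C(C)(C)C | intermediate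
36 | CNP0226727.2 | CC(=O)OC/C1=C/[C@@H]2OC(=O)[C@H](C)[C@@]2(O)[C@@H](OC(C)=O)[C@H]2C(C)=CC[C@H](OC(C)=O)[C@]2(C)[C@@H](OC(C)=O)C[C@H]1O | target

**Summary**

Total step count: 25. Longest linear sequence: 24 steps (steps 1–4 and 6–25; step 5 is a one-step side branch).

Steps most likely to fail:

Step 22. The allylpalladium intermediate may be captured at the internal carbon (1,2-addition), the tertiary hydroxyl may compete with the carboxylate, or the intermediate may lose a β-hydrogen before acetate arrives. Fallback: from 32, iodine and NaHCO3 in MeCN at 0 °C should bring about a 5-exo iodolactonization across C6=C7 with the same facial bias at C7, giving the C6-iodo γ-lactone F1, an allylic iodide next to the exocyclic C5=C16 bond. AgOAc in AcOH should then ionize the iodide and deliver acetate to the primary C16 with allylic transposition (SN2′ acetolysis), which comes back to the route at 33.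

Step 21. The medium-ring closure may fail through oligomerization by cross-metathesis, through exo-mode enyne cyclization to a nine-membered ring, or through E/Z scrambling, because the alkene partner sits on a fully substituted carbon. Fallback: close the ring before the quaternary centre exists. From 27, where C8 is still a trigonal and unhindered carbonyl carbon, the same ruthenium-catalysed enyne metathesis under ethylene should give the macrocyclic cross-conjugated trienone F2. The lithium enolate of 28 is then added to the ring ketone at −78 °C to give the macrocyclic allyl ester F3, and Pd(PPh3)4 with morpholine removes the allyl group, which comes back to the route at 32.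

Step 19. The enolate may add in the conjugate sense to the vinyl ketone, the simple diastereoselection at C17 or the facial selection at C8 may be poor, and the tertiary aldolate may revert on warming. Fallback: reagent control by an auxiliary instead of substrate control. From 27, the lithium (Z)-enolate of (S)-4-benzyl-3-propanoyloxazolidin-2-one (auxiliary-controlled enolate face for C17, closed transition state for C8) should give the aldol imide F4. LiOH with H2O2 in THF–H2O at 0 °C then cleaves the auxiliary, which comes back to the route at 30.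

Further compounds

F1 | step 22 | C6-iodo γ-lactone with exocyclic C5=C16 (iodolactone of 32) | C=C1[C@@H](I)[C@@H]2OC(=O)[C@H](C)[C@@]2(O)[C@@H](O[Si](CC)(CC)CC)[C@H]2C(C)=CC[C@H](OC(C)=O)[C@]2(C)[C@@H](OC(C)=O)C[C@H]1O[Si](c3ccccc3)(c3ccccc3)C(C)(C)C
F2 | step 21 | macrocyclic cross-conjugated trienone (C8 ketone in the ten-membered ring) | C=C1/C=C\C(=O)[C@@H](O[Si](CC)(CC)CC)[C@H]2C(C)=CC[C@H](OC(C)=O)[C@]2(C)[C@@H](OC(C)=O)C[C@H]1O[Si](c3ccccc3)(c3ccccc3)C(C)(C)C
F3 | step 21 | macrocyclic allyl ester (aldol adduct of F2) | C=C1/C=C\[C@@](O)([C@@H](C)C(=O)OCC=C)[C@@H](O[Si](CC)(CC)CC)[C@H]2C(C)=CC[C@H](OC(C)=O)[C@]2(C)[C@@H](OC(C)=O)C[C@H]1O[Si](c3ccccc3)(c3ccccc3)C(C)(C)C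
F4 | step 19 | aldol imide of (S)-4-benzyloxazolidin-2-one | CC(=O)O[C@H]1CC=C(C)[C@H]([C@H](O[Si](CC)(CC)CC)[C@@](O)(C=C)[C@@H](C)C(=O)N2C(=O)OC[C@@H]2Cc2ccccc2)[C@@]1(C)[C@@H](OC(C)=O)C[C@@H](O[Si](c2ccccc2)(c2ccccc2)C(C)(C)C)C#C
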